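**Assumption:** the absolute configuration is taken directly from the SMILES. That is C2 = R and the carbinol carbon = R by CIP. Both alkenes are E.

**Retrosynthesis**
- The target is disconnected at C5–C6. A Negishi coupling joins a chromanylethylzinc iodide (9, 15 heavy atoms of target skeleton) to an (E)-vinyl iodide carrying the whole oxidised farnesyl-type chain (16, 15 heavy atoms). Both phenol and carbinol are silyl-protected during the coupling.
- The chromane ring is the only ring formed. It closes in Step 5 by Pd(II)-catalysed asymmetric Wacker-type oxycarbonylation of an o-homoprenylphenol, which sets the quaternary C2. The arene comes from o-cresol.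
- Chain 16 comes from 4-pentyn-1-ol by Zr-catalysed carboalumination/iodination, E-selective Wittig to an α-methyl enal, Brown allylation to set the carbinol, and cross-metathesis to install the prenyl terminus.

---

**Step 1**
Reactants: 1, o-cresol
Product: 2, 2-methylbenzene-1,4-diol
Conditions: K2S2O8, aq. NaOH, 0 °C → rt; then HCl, 100 °C
Reagents that add atoms: potassium persulfate, [K+].[K+].[O-]S(=O)(=O)OOS(=O)(=O)[O-] (supplies the new O)
Why: Elbs persulfate oxidation hydroxylates phenols para to OH (via the aryl sulfate, hydrolysed by HCl), so the 4-position of o-cresol is oxygenated. The yield is modest.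

**Step 2**
Reactants: 2
Product: 3, 4-[(tert-butyldimethylsilyl)oxy]-2-methylphenol
Conditions: TBSCl (1.0 equiv), imidazole, DMF, 0 °C
Reagents that add atoms: TBSCl, CC(C)(C)[Si](C)(C)Cl
Why: The OH ortho to the methyl group is hindered, so silylation occurs at the 4-OH. This leaves the ring-oxygen phenol free and the future C6–O protected.

**Step 3**
Reactants: 3
Product: 4, 2-bromo-4-[(tert-butyldimethylsilyl)oxy]-6-methylphenol
Conditions: NBS (1.0 equiv), i-Pr2NH (cat.), CH2Cl2, 0 °C
Reagents that add atoms: NBS, BrN1C(=O)CCC1=O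
Why: Amine-mediated NBS bromination of phenols is ortho-selective. The para position is blocked and the other ortho position carries the methyl group.

**Step 4**
Reactants: 4; 5, 4-bromo-2-methylbut-1-ene
Product: 6, 4-[(tert-butyldimethylsilyl)oxy]-2-methyl-6-(3-methylbut-3-en-1-yl)phenol
Conditions: (i) 5, Zn dust, LiCl, TMSCl (cat.), THF, 40 °C, giving (3-methylbut-3-en-1-yl)ZnBr; (ii) 4 (zinc reagent in excess), PdCl2(dppf) (5 mol%), THF, 60 °C
Reagents that add atoms: none
Why: Negishi coupling of a primary alkylzinc with an aryl bromide installs the homoprenyl chain. The zinc reagent is used in excess to cover the free phenol.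

**Step 5**
Reactants: 6
Product: 7, methyl 2-[(2S)-6-(TBSO)-2,8-dimethylchroman-2-yl]acetate. The spatial arrangement is that of the target C2; the descriptor is S here because CIP priorities change along the route.
Conditions: Pd(TFA)2 (10 mol%), chiral BOXAX bis(oxazoline) ligand (enantiomer chosen to give 7 as drawn), p-benzoquinone, CO (1 atm), MeOH, 25 °C
Reagents that add atoms: carbon monoxide, [C-]#[O+]; methanol, CO
Why: Wacker-type oxycarbonylation. The phenol adds Markovnikov (6-exo) across the 1,1-disubstituted alkene on a Pd(II)–chiral ligand complex. The resulting neopentyl-type Pd–CH2 inserts CO and is trapped by MeOH, with benzoquinone reoxidising Pd(0). The ligand controls enantiofacial attack, which sets the quaternary C2 and forms the chromane ring.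

**Step 6**
Reactants: 7
Product: 8, 2-[(2S)-6-(TBSO)-2,8-dimethylchroman-2-yl]ethan-1-ol
Conditions: DIBAL-H (2.5 equiv), CH2Cl2, −78 → 0 °C
Reagents that add atoms: none
Why: Hydride reduction of the ester to the primary alcohol. The aryl TBS ether and the stereocentre are untouched.

**Step 7**
Reactants: 8
Product: 9, tert-butyl{[(2S)-2-(2-iodoethyl)-2,8-dimethylchroman-6-yl]oxy}dimethylsilane
Conditions: PPh3, I2, imidazole, CH2Cl2, 0 °C → rt
Reagents that add atoms: iodine, II
Why: Appel/Garegg iodination converts the primary OH to the iodide by SN2, far from the quaternary centre.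

**Step 8**
Reactants: 10, 4-pentyn-1-ol
Product: 11, (4E)-5-iodo-4-methylpent-4-en-1-ol
Conditions: (i) Me3Al, Cp2ZrCl2 (cat.), CH2Cl2, 0 °C → rt; (ii) I2, THF, −30 → 0 °C
Reagents that add atoms: trimethylaluminium, C[Al](C)C; iodine, II
Why: Negishi Zr-catalysed carboalumination is a syn addition of Me–Al across the terminal alkyne. Iodinolysis gives the E-trisubstituted vinyl iodide, which becomes the C6=C7 alkene.

**Step 9**
Reactants: 11
Product: 12, (4E)-5-iodo-4-methylpent-4-enal
Conditions: Dess–Martin periodinane, NaHCO3, CH2Cl2, 0 °C → rt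
Reagents that add atoms: none
Why: Mild oxidation of the primary alcohol to the aldehyde that leaves the vinyl iodide alone.

**Step 10**
Reactants: 12
Product: 13, (2E,6E)-7-iodo-2,6-dimethylhepta-2,6-dienal
Conditions: Ph3P=C(Me)CHO (1.2 equiv), toluene, 80 °C
Reagents that add atoms: 2-(triphenylphosphoranylidene)propanal, CC(C=O)=P(c1ccccc1)(c1ccccc1)c1ccccc1 (transfers the C(Me)CHO unit)
Why: A stabilised-ylide Wittig reaction gives the E-α-methyl enal, fixing the C10=C11 geometry as E.

**Step 11**
Reactants: 13
Product: 14, (4R,5E,9E)-10-iodo-5,9-dimethyldeca-1,5,9-trien-4-ol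
Conditions: (+)-Ipc2B(allyl) (from (−)-α-pinene), Et2O, −78 °C; then NaOH, H2O2
Reagents that add atoms: B-allyldiisopinocampheylborane, C=CCB(C1CC2CC(C1C)C2(C)C)C1CC2CC(C1C)C2(C)C (supplies the allyl group; the (+)-enantiomer is used)
Why: Brown asymmetric allylboration proceeds through a chair transition state with the Ipc ligands controlling the aldehyde face. This sets the carbinol (C12) as R, and the vinyl iodide and the alkene are unaffected.

**Step 12**
Reactants: 14
Product: 15, tert-butyl{[(4R,5E,9E)-10-iodo-5,9-dimethyldeca-1,5,9-trien-4-yl]oxy}dimethylsilane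
Conditions: TBSOTf, 2,6-lutidine, CH2Cl2, −78 °C
Reagents that add atoms: TBSOTf, C[Si](C)(C(C)(C)C)OS(=O)(=O)C(F)(F)F
Why: The triflate silylates the hindered secondary allylic alcohol without touching the stereocentre. This protects it for the organozinc coupling.

**Step 13**
Reactants: 15
Product: 16, tert-butyl{[(1E,5E,7R)-1-iodo-2,6,10-trimethylundeca-1,5,9-trien-7-yl]oxy}dimethylsilane
Conditions: 2-methyl-2-butene (20 equiv), Grubbs II (5 mol%), CH2Cl2, 40 °C
Reagents that add atoms: 2-methyl-2-butene, CC=C(C)C (supplies the =CMe2 terminus)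
Why: Cross-metathesis converts the unhindered monosubstituted allyl alkene into the prenyl-type Me2C=CH– terminus. The hindered trisubstituted alkenes and the vinyl iodide react much more slowly.

**Step 14**
Reactants: 9; 16
Product: 17, bis-TBS ether of the target
Conditions: (i) 9, Zn dust, LiCl, TMSCl (cat.), THF, 40 °C, giving the alkylzinc iodide; (ii) 16, Pd(PPh3)4 (5 mol%), THF, 40 °C
Reagents that add atoms: none
Why: Negishi coupling of a primary alkylzinc with an alkenyl iodide forms the C5–C6 bond. It retains the E geometry of C6=C7 and leaves both stereocentres untouched.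

**Step 15**
Reactants: 17
Product: 18, sargachromanol C
Conditions: TBAF (4 equiv), THF, 0 → 40 °C
Reagents that add atoms: none
Why: Fluoride removes the aryl TBS ether and the hindered allylic TBS ether. The alkenes and stereocentres are untouched.

---

**Compound list**

1 | o-cresol | Cc1ccccc1O | starting material
2 | 2-methylbenzene-1,4-diol | Cc1cc(O)ccc1O | intermediate
3 | 4-(TBSO)-2-methylphenol | Cc1cc(O[Si](C)(C)C(C)(C)C)ccc1O | intermediate
4 | 2-bromo-4-(TBSO)-6-methylphenol | Cc1cc(O[Si](C)(C)C(C)(C)C)cc(Br)c1O | intermediate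
5 | 4-bromo-2-methylbut-1-ene | C=C(C)CCBr | starting material
6 | 4-(TBSO)-2-methyl-6-(3-methylbut-3-enyl)phenol | C=C(C)CCc1cc(O[Si](C)(C)C(C)(C)C)cc(C)c1O | intermediate
7 | methyl (2S)-6-(TBSO)-2,8-dimethylchroman-2-ylacetate | COC(=O)C[C@]1(C)CCc2cc(O[Si](C)(C)C(C)(C)C)cc(C)c2O1 | intermediate
8 | 2-[(2S)-6-(TBSO)-2,8-dimethylchroman-2-yl]ethanol | OCC[C@]1(C)CCc2cc(O[Si](C)(C)C(C)(C)C)cc(C)c2O1 | intermediate
9 | (2S)-2-(2-iodoethyl)-6-(TBSO)-2,8-dimethylchromane | ICC[C@]1(C)CCc2cc(O[Si](C)(C)C(C)(C)C)cc(C)c2O1 | intermediate
10 | 4-pentyn-1-ol | C#CCCO | starting material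
11 | (4E)-5-iodo-4-methylpent-4-en-1-ol | OCCC/C(C)=C/I | intermediate
12 | (4E)-5-iodo-4-methylpent-4-enal | O=CCC/C(C)=C/I | intermediate
13 | (2E,6E)-7-iodo-2,6-dimethylhepta-2,6-dienal | O=C/C(C)=C/CC/C(C)=C/I | intermediate
14 | (4R,5E,9E)-10-iodo-5,9-dimethyldeca-1,5,9-trien-4-ol | C=CC[C@@H](O)/C(C)=C/CC/C(C)=C/I | intermediate
15 | TBS ether of 14 | C=CC[C@@H](O[Si](C)(C)C(C)(C)C)/C(C)=C/CC/C(C)=C/I | intermediate
16 | (1E,5E,7R)-1-iodo-2,6,10-trimethylundeca-1,5,9-trien-7-yl TBS ether | CC(C)=CC[C@@H](O[Si](C)(C)C(C)(C)C)/C(C)=C/CC/C(C)=C/I | intermediate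
17 | bis-TBS-sargachromanol C | CC(C)=CC[C@@H](O[Si](C)(C)C(C)(C)C)/C(C)=C/CC/C(C)=C/CC[C@]1(C)CCc2cc(O[Si](C)(C)C(C)(C)C)cc(C)c2O1 | intermediate
18 | sargachromanol C | CC(C)=CC[C@@H](O)/C(C)=C/CC/C(C)=C/CC[C@]1(C)CCc2cc(O)cc(C)c2O1 | target

---

**Total step count:** 15.
**Longest linear sequence:** 9 (Steps 1–7, 14, 15).

**Three steps most likely to fail**
1. **Step 5 (asymmetric Wacker oxycarbonylation).** The electron-rich p-silyloxyphenol may be oxidised by benzoquinone or Pd(II), and the ee may be low.
   - Fallback: build racemic chromane alcohol 8 by a non-asymmetric cyclisation, then resolve it by lipase-catalysed acetylation (CAL-B, vinyl acetate) or preparative chiral HPLC. This replaces the catalytic asymmetric ring closure with a resolution.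
2. **Step 13 (cross-metathesis).** It may scramble the trisubstituted alkenes or be poisoned by the vinyl iodide.
   - Fallback: re-sequence fragment 16. Carry 5-TMS-4-pentyn-1-ol through the Wittig, allylation, silylation and cross-metathesis steps, then desilylate and do the carboalumination/iodination last.
3. **Step 4 (Negishi on the free ortho-bromophenol).** Pd–H may isomerise the 1,1-disubstituted alkene, and the free phenol may interfere.
   - Fallback: ortho-formylate phenol 3 (MgCl2, Et3N, paraformaldehyde), do a Wittig with the isoprenyl-type phosphonium ylide (Ph3P=CH–C(Me)=CH2) to give an aryl diene, then reduce the disubstituted alkene selectively with diimide. This gives the same Wacker substrate 6 by a different disconnection.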